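**Retrosynthetic overview**

1. The target is epimesquitol-(4β→6)-epioritin-4α-ol (upper unit 2R,3R,4S; lower unit 2R,3R,4R); the last operations only remove three aryl pivalates and two diphenylmethylene ketals from the fully assembled dimer.
2. Key disconnection: the lower pyran ring is cut at O-1–C-2 and C-4–C-4a into a phenol (lower A ring already bonded to the complete upper unit) and a cis-(2S,3S)-3-aryloxirane-2-carbaldehyde; forward, a titanium-phenolate ortho-hydroxyalkylation followed in the same flask by 6-endo epoxide opening (formal [3+3] annulation) closes this ring last and sets C-2, C-3 and C-4.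
3. Enabling feature: in the lower unit O-1 and C-4a are an ortho O/C pair of the pyrogallol A ring, and C-4a is the only C–H ortho to a free phenol once C-6 bears the upper unit and O-7/O-8 are locked in a temporary dioxole ring; C-2, C-3 and C-4 all carry oxygen in an all-cis array with C-2 benzylic, which is the imprint of a cis-epoxy aldehyde opened with inversion at its benzylic carbon.
4. Interflavanyl bond C-4(upper)–C-6(lower): Friedel–Crafts capture of the upper C-4 benzylic cation by a TIPS-protected pyrogallol ketal, para to OSi and trans to the upper 3-OH; the upper unit comes from the same annulation on the simple phenol (its C-4 configuration is erased on ionisation).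
5. Ring order: protecting dioxole rings (not in the target) → upper pyran ring → C-4–C-6 bond → lower pyran ring; both epoxy aldehydes come from Z-allylic alcohols by Sharpless epoxidation and Dess–Martin oxidation.

Key step: step 16

Remark: flavan numbering is used (O-1, C-2, C-3, C-4, C-4a, C-5 to C-8, C-8a; B ring primed); "upper" is the epimesquitol unit and "lower" the teracacidin unit. The configuration at upper C-4 is given as 4β (trans to the 3-OH) rather than by a CIP letter.

**Route**

Step 1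
Reactants: 1 pyrogallol (benzene-1,2,3-triol)
Product: 2 2,2-diphenyl-1,3-benzodioxol-4-ol
Conditions: Ph2CCl2 (1.1 equiv), neat, 170 °C, N2 sweep
Reagents that add atoms: dichlorodiphenylmethane ClC(Cl)(c1ccccc1)c1ccccc1
Why: Ketalisation of a catechol pair with a gem-dichloride can give only this one 1,2-ketal, which leaves a single free phenol (future O-1) with a single free ortho C–H (future C-4a).

Step 2
Reactants: 2 2,2-diphenyl-1,3-benzodioxol-4-ol
Product: 3 triisopropyl[(2,2-diphenyl-1,3-benzodioxol-4-yl)oxy]silane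
Conditions: TIPSCl, imidazole, DMF, rt
Reagents that add atoms: chlorotriisopropylsilane CC(C)[Si](Cl)(C(C)C)C(C)C
Why: Standard silylation of a phenol; the bulky silyl group is there to shield its ortho position in step 9.

Step 3
Reactants: 4 4-bromocatechol (4-bromobenzene-1,2-diol)
Product: 5 4-bromo-1,2-phenylene bis(2,2-dimethylpropanoate)
Conditions: PivCl, Et3N, DMAP (cat.), CH2Cl2, 0 °C → rt
Reagents that add atoms: pivaloyl chloride CC(C)(C)C(Cl)=O
Why: Acylation of both phenols; acyloxy rather than alkoxy groups are chosen so that the later aryl epoxide behaves like a phenyl epoxide (stable, opened by SN2).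

Step 4
Reactants: 5 4-bromo-1,2-phenylene bis(2,2-dimethylpropanoate); 6 propargyl alcohol (prop-2-yn-1-ol)
Product: 7 4-(3-hydroxyprop-1-yn-1-yl)-1,2-phenylene bis(2,2-dimethylpropanoate)
Conditions: Pd(PPh3)2Cl2 (cat.), CuI (cat.), Et3N, THF, 60 °C
Reagents that add atoms: none
Why: Sonogashira coupling of an aryl bromide with a terminal alkyne; the tertiary amine base does not attack the hindered aryl pivalates.

Step 5
Reactants: 7 4-(3-hydroxyprop-1-yn-1-yl)-1,2-phenylene bis(2,2-dimethylpropanoate)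
Product: 8 4-[(Z)-3-hydroxyprop-1-en-1-yl]-1,2-phenylene bis(2,2-dimethylpropanoate)
Conditions: H2 (1 atm), Lindlar catalyst, quinoline, EtOAc, rt
Reagents that add atoms: none
Why: Lindlar semihydrogenation adds H2 syn to the alkyne and so gives the Z-allylic alcohol.

Step 6
Reactants: 8 4-[(Z)-3-hydroxyprop-1-en-1-yl]-1,2-phenylene bis(2,2-dimethylpropanoate)
Product: 9 [(2R,3S)-3-[3,4-bis(pivaloyloxy)phenyl]oxiran-2-yl]methanol (cis)
Conditions: Ti(OiPr)4 (cat.), D-(−)-diethyl tartrate (cat.), t-BuOOH, 4 Å MS, CH2Cl2, −20 °C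
Reagents that add atoms: tert-butyl hydroperoxide CC(C)(C)OO
Why: Sharpless asymmetric epoxidation; D-(−)-tartrate should set 2R at the carbinol-bearing carbon and the Z geometry translates into the cis (2R,3S) epoxide, with Z substrates expected to react more slowly than E ones.

Step 7
Reactants: 9 [(2R,3S)-3-[3,4-bis(pivaloyloxy)phenyl]oxiran-2-yl]methanol
Product: 10 (2S,3S)-3-[3,4-bis(pivaloyloxy)phenyl]oxirane-2-carbaldehyde (cis)
Conditions: Dess–Martin periodinane, NaHCO3, CH2Cl2, 0 °C → rt; used at once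
Reagents that add atoms: none
Why: Dess–Martin oxidation under buffered, non-basic conditions should keep the epimerisable cis-epoxy aldehyde intact (the C-2 letter changes from R to S only through CIP priorities).

Step 8
Reactants: 2 2,2-diphenyl-1,3-benzodioxol-4-ol; 10 (2S,3S)-3-[3,4-bis(pivaloyloxy)phenyl]oxirane-2-carbaldehyde
Product: 13 (2R,3R,4R)-2-[3,4-bis(pivaloyloxy)phenyl]-7,8-(diphenylmethylenedioxy)flavan-3,4-diol, via titanium phenolate 11 (not isolated), via epoxy carbinol 12 (not isolated)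
Conditions: Ti(OiPr)4 (1.05 equiv), toluene, rt, then evaporation of i-PrOH; 10, CH2Cl2, −20 °C → rt; aq. Rochelle salt
Reagents that add atoms: none
Why: Proposed new method: titanium phenolate 11 should add through its only free ortho carbon to the coordinated aldehyde of 10 (closest known reaction: ortho-specific hydroxyalkylation of titanium and magnesium phenolates with α-oxygenated aldehydes) to give the titanium-bound epoxy carbinol 12, a 2,3-epoxy-1-ol titanate of the kind that undergoes the known Ti(OiPr)4-mediated C-3-selective epoxide opening, so that the titanium-bound phenolate oxygen closes the pyran ring by 6-endo attack with inversion at the benzylic carbon, turning the cis-(2S,3S) epoxide into the 2,3-cis (2R,3R) flavan while Felkin–Anh addition gives the 3,4-cis carbinol (the C-4 configuration is irrelevant here because C-4 is ionised in step 9).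

Step 9
Reactants: 13 (2R,3R,4R)-2-[3,4-bis(pivaloyloxy)phenyl]-7,8-(diphenylmethylenedioxy)flavan-3,4-diol; 3 triisopropyl[(2,2-diphenyl-1,3-benzodioxol-4-yl)oxy]silane
Product: 14 (2R,3R)-2-[3,4-bis(pivaloyloxy)phenyl]-7,8-(diphenylmethylenedioxy)-4β-[2,2-diphenyl-7-(triisopropylsilyloxy)-1,3-benzodioxol-4-yl]flavan-3-ol (2,3-cis-3,4-trans)
Conditions: BF3·OEt2 (cat.), 4 Å MS, CH2Cl2, −40 → 0 °C; 3 (4 equiv), slow addition of 13
Reagents that add atoms: none
Why: Lewis-acid ionisation of a flavan-3,4-diol at C-4 (cation stabilised by O-1 and the para O-7) and Friedel–Crafts capture by an oxygenated arene is the standard interflavanyl bond formation; attack should occur para to OTIPS (its ortho position is shielded, the position next to the tied-back dioxole oxygen is open) and trans to the axial 3-OH of the 2,3-cis unit (4β), with the excess of 3 suppressing self-condensation.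

Step 10
Reactants: 14 the TIPS ether from step 9
Product: 15 (2R,3R)-2-[3,4-bis(pivaloyloxy)phenyl]-7,8-(diphenylmethylenedioxy)-4β-(7-hydroxy-2,2-diphenyl-1,3-benzodioxol-4-yl)flavan-3-ol
Conditions: TBAF, AcOH, THF, 0 °C
Reagents that add atoms: none
Why: Fluoride cleavage of an aryl silyl ether; buffering with acetic acid keeps the liberated phenolate from attacking the aryl pivalates.

Step 11
Reactants: 16 4-iodophenol
Product: 17 4-iodophenyl 2,2-dimethylpropanoate
Conditions: PivCl, Et3N, DMAP (cat.), CH2Cl2, 0 °C → rt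
Reagents that add atoms: pivaloyl chloride CC(C)(C)C(Cl)=O
Why: Phenol acylation; the 4-pivaloyloxy group will later keep the benzylic epoxide opening in the SN2 regime.

Step 12
Reactants: 17 4-iodophenyl 2,2-dimethylpropanoate; 6 propargyl alcohol
Product: 18 4-(3-hydroxyprop-1-yn-1-yl)phenyl 2,2-dimethylpropanoate
Conditions: Pd(PPh3)2Cl2 (cat.), CuI (cat.), Et3N, THF, rt
Reagents that add atoms: none
Why: Sonogashira coupling of an aryl iodide, which proceeds at room temperature.

Step 13
Reactants: 18 4-(3-hydroxyprop-1-yn-1-yl)phenyl 2,2-dimethylpropanoate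
Product: 19 4-[(Z)-3-hydroxyprop-1-en-1-yl]phenyl 2,2-dimethylpropanoate
Conditions: H2 (1 atm), Lindlar catalyst, quinoline, EtOAc, rt
Reagents that add atoms: none
Why: Lindlar semihydrogenation gives the Z-alkene by syn addition of H2.

Step 14
Reactants: 19 4-[(Z)-3-hydroxyprop-1-en-1-yl]phenyl 2,2-dimethylpropanoate
Product: 20 [(2R,3S)-3-(4-pivaloyloxyphenyl)oxiran-2-yl]methanol (cis)
Conditions: Ti(OiPr)4 (cat.), D-(−)-diethyl tartrate (cat.), t-BuOOH, 4 Å MS, CH2Cl2, −20 °C
Reagents that add atoms: tert-butyl hydroperoxide CC(C)(C)OO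
Why: Sharpless asymmetric epoxidation of the Z-allylic alcohol with D-(−)-tartrate should give the cis (2R,3S) epoxy alcohol, as in step 6.

Step 15
Reactants: 20 [(2R,3S)-3-(4-pivaloyloxyphenyl)oxiran-2-yl]methanol
Product: 21 (2S,3S)-3-(4-pivaloyloxyphenyl)oxirane-2-carbaldehyde (cis)
Conditions: Dess–Martin periodinane, NaHCO3, CH2Cl2, 0 °C → rt; used at once
Reagents that add atoms: none
Why: Buffered Dess–Martin oxidation, as in step 7, avoids epimerisation of the cis-epoxy aldehyde.

Step 16
Reactants: 15 the phenol from step 10; 21 (2S,3S)-3-(4-pivaloyloxyphenyl)oxirane-2-carbaldehyde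
Product: 24 protected dimer 6-{(2R,3R)-2-[3,4-bis(pivaloyloxy)phenyl]-3-hydroxy-7,8-(diphenylmethylenedioxy)flavan-4β-yl}-(2R,3R,4R)-2-(4-pivaloyloxyphenyl)-7,8-(diphenylmethylenedioxy)flavan-3,4-diol, via bis-titanate 22 (not isolated), via epoxy carbinol 23 (not isolated)
Conditions: Ti(OiPr)4 (2.1 equiv), toluene, rt, then evaporation of i-PrOH; 21 (1.3 equiv), CH2Cl2, −20 °C → rt; aq. Rochelle salt
Reagents that add atoms: none
Why: Proposed new method: the bis(triisopropoxytitanium) derivative 22 binds aldehyde 21 at the phenolate titanium and its only free ortho carbon (lower C-4a) adds to the carbonyl through a six-membered transition state (closest known reaction: ortho-hydroxyalkylation of metal phenolates with α-oxygenated aldehydes), giving the titanium-bound epoxy carbinol 23; this is a 2,3-epoxy-1-ol titanate, the species involved in the known Ti(OiPr)4-mediated C-3-selective opening of epoxy alcohols, and the titanium-bound phenolate O-1 opens it at the benzylic carbon. The ring is closed by a 6-endo-tet epoxide opening, so the whole process is a formal [3+3] annulation of the C-4a/O-1 dinucleophile with the C-4/C-2 dielectrophile; the 5-exo mode (attack at C-3) is disfavoured by benzylic activation and by the distal-carbon preference of the titanium chelate. C-4 (R) is set by Felkin–Anh addition anti to the epoxide C–O bond under the non-chelating Ti(OiPr)3 centre (erythro carbinol, hence 3,4-cis), C-2 (R) by inversion of the (3S) benzylic epoxide carbon, and C-3 (R) is carried over from the epoxide, so the cis-epoxide maps onto the 2,3-cis-3,4-cis triad. The selectivities needed are ortho regiochemistry (C-4a is the only C–H ortho to a free phenol because C-6 carries the upper unit and O-7/O-8 are locked in the ketal), SN2 rather than SN1 opening (the 4-pivaloyloxy group makes the aryl no better a cation stabiliser than phenyl) and chemoselectivity for the aldehyde over the aryl pivalates (a mild oxophilic titanium alkoxide at or below room temperature).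

Step 17
Reactants: 24 the protected dimer from step 16
Product: 25 6-[(2R,3R)-2-(3,4-dihydroxyphenyl)-3-hydroxy-7,8-(diphenylmethylenedioxy)flavan-4β-yl]-(2R,3R,4R)-2-(4-hydroxyphenyl)-7,8-(diphenylmethylenedioxy)flavan-3,4-diol
Conditions: NaOMe (3.3 equiv), MeOH/THF, 0 °C → rt, Ar; then AcOH
Reagents that add atoms: none
Why: Methanolysis of aryl pivalates while the oxidation-prone pyrogallol rings are still ketalised; low temperature and exclusion of air should prevent catechol oxidation and quinone-methide epimerisation at C-2.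

Step 18
Reactants: 25 the bis-ketal from step 17
Product: 26 epimesquitol-(4β→6)-epioritin-4α-ol, (2R,3R,4S)-2-(3,4-dihydroxyphenyl)-4-[(2R,3R,4R)-3,4,7,8-tetrahydroxy-2-(4-hydroxyphenyl)chroman-6-yl]chroman-3,7,8-triol
Conditions: H2 (1 atm), Pd(OH)2/C, THF/MeOH, rt
Reagents that add atoms: none
Why: Hydrogenolysis of the two benzophenone ketals (doubly benzylic C–O bonds) under neutral conditions releases the four A-ring phenols; the secondary C-4 alcohol and the C-2–O-1 bonds are expected to survive a short reaction at 1 atm, since flavan-3,4-diols are themselves end-points of catalytic hydrogenation.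

**Compound list**

1 | pyrogallol | Oc1cccc(O)c1O | starting material
2 | 2,2-diphenyl-1,3-benzodioxol-4-ol | Oc1cccc2OC(c3ccccc3)(c3ccccc3)Oc12 | intermediate
3 | triisopropyl[(2,2-diphenyl-1,3-benzodioxol-4-yl)oxy]silane | CC(C)[Si](C(C)C)(C(C)C)Oc1cccc2OC(c3ccccc3)(c3ccccc3)Oc12 | intermediate
4 | 4-bromocatechol | Oc1ccc(Br)cc1O | starting material
5 | 4-bromo-1,2-phenylene bis(2,2-dimethylpropanoate) | CC(C)(C)C(=O)Oc1ccc(Br)cc1OC(=O)C(C)(C)C | intermediate
6 | propargyl alcohol | OCC#C | starting material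
7 | 4-(3-hydroxyprop-1-yn-1-yl)-1,2-phenylene bis(2,2-dimethylpropanoate) | CC(C)(C)C(=O)Oc1ccc(C#CCO)cc1OC(=O)C(C)(C)C | intermediate
8 | 4-[(Z)-3-hydroxyprop-1-en-1-yl]-1,2-phenylene bis(2,2-dimethylpropanoate) | CC(C)(C)C(=O)Oc1ccc(/C=C\CO)cc1OC(=O)C(C)(C)C | intermediate
9 | [(2R,3S)-3-[3,4-bis(pivaloyloxy)phenyl]oxiran-2-yl]methanol (cis) | OC[C@H]1O[C@H]1c1ccc(OC(=O)C(C)(C)C)c(OC(=O)C(C)(C)C)c1 | intermediate
10 | (2S,3S)-3-[3,4-bis(pivaloyloxy)phenyl]oxirane-2-carbaldehyde (cis) | O=C[C@H]1O[C@H]1c1ccc(OC(=O)C(C)(C)C)c(OC(=O)C(C)(C)C)c1 | intermediate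
11 | triisopropoxytitanium 2,2-diphenyl-1,3-benzodioxol-4-olate | CC(C)O[Ti](OC(C)C)(OC(C)C)Oc1cccc2OC(c3ccccc3)(c3ccccc3)Oc12 | intermediate (not isolated)
12 | (R)-(4-hydroxy-2,2-diphenyl-1,3-benzodioxol-5-yl)[(2R,3S)-3-[3,4-bis(pivaloyloxy)phenyl]oxiran-2-yl]methanol, titanium-bound in the flask, drawn as the free phenol | Oc1c(ccc2OC(c3ccccc3)(c3ccccc3)Oc12)[C@@H](O)[C@H]1O[C@H]1c1ccc(OC(=O)C(C)(C)C)c(OC(=O)C(C)(C)C)c1 | intermediate (not isolated)
13 | (2R,3R,4R)-2-[3,4-bis(pivaloyloxy)phenyl]-7,8-(diphenylmethylenedioxy)flavan-3,4-diol (all-cis, protected melacacidin) | CC(C)(C)C(=O)Oc1ccc([C@H]2Oc3c(ccc4OC(c5ccccc5)(c5ccccc5)Oc34)[C@@H](O)[C@H]2O)cc1OC(=O)C(C)(C)C | intermediate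
14 | (2R,3R)-2-[3,4-bis(pivaloyloxy)phenyl]-7,8-(diphenylmethylenedioxy)-4β-[2,2-diphenyl-7-(triisopropylsilyloxy)-1,3-benzodioxol-4-yl]flavan-3-ol | CC(C)[Si](C(C)C)(C(C)C)Oc1ccc([C@H]2c3ccc4OC(c5ccccc5)(c5ccccc5)Oc4c3O[C@H](c3ccc(OC(=O)C(C)(C)C)c(OC(=O)C(C)(C)C)c3)[C@@H]2O)c2OC(c3ccccc3)(c3ccccc3)Oc12 | intermediate
15 | (2R,3R)-2-[3,4-bis(pivaloyloxy)phenyl]-7,8-(diphenylmethylenedioxy)-4β-(7-hydroxy-2,2-diphenyl-1,3-benzodioxol-4-yl)flavan-3-ol | Oc1ccc([C@H]2c3ccc4OC(c5ccccc5)(c5ccccc5)Oc4c3O[C@H](c3ccc(OC(=O)C(C)(C)C)c(OC(=O)C(C)(C)C)c3)[C@@H]2O)c2OC(c3ccccc3)(c3ccccc3)Oc12 | intermediate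
16 | 4-iodophenol | Oc1ccc(I)cc1 | starting material
17 | 4-iodophenyl 2,2-dimethylpropanoate | CC(C)(C)C(=O)Oc1ccc(I)cc1 | intermediate
18 | 4-(3-hydroxyprop-1-yn-1-yl)phenyl 2,2-dimethylpropanoate | CC(C)(C)C(=O)Oc1ccc(C#CCO)cc1 | intermediate
19 | 4-[(Z)-3-hydroxyprop-1-en-1-yl]phenyl 2,2-dimethylpropanoate | CC(C)(C)C(=O)Oc1ccc(/C=C\CO)cc1 | intermediate
20 | [(2R,3S)-3-(4-pivaloyloxyphenyl)oxiran-2-yl]methanol (cis) | OC[C@H]1O[C@H]1c1ccc(OC(=O)C(C)(C)C)cc1 | intermediate
21 | (2S,3S)-3-(4-pivaloyloxyphenyl)oxirane-2-carbaldehyde (cis) | O=C[C@H]1O[C@H]1c1ccc(OC(=O)C(C)(C)C)cc1 | intermediate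
22 | bis(triisopropoxytitanium) derivative of 15 (phenolate and upper 3-alkoxide) | CC(C)O[Ti](OC(C)C)(OC(C)C)Oc1ccc([C@H]2c3ccc4OC(c5ccccc5)(c5ccccc5)Oc4c3O[C@H](c3ccc(OC(=O)C(C)(C)C)c(OC(=O)C(C)(C)C)c3)[C@@H]2O[Ti](OC(C)C)(OC(C)C)OC(C)C)c2OC(c3ccccc3)(c3ccccc3)Oc12 | intermediate (not isolated)
23 | 15 carrying at lower C-4a the (R)-hydroxy[(2R,3S)-3-(4-pivaloyloxyphenyl)oxiran-2-yl]methyl group, titanium-bound in the flask, drawn as the free phenol | Oc1c(cc([C@H]2c3ccc4OC(c5ccccc5)(c5ccccc5)Oc4c3O[C@H](c3ccc(OC(=O)C(C)(C)C)c(OC(=O)C(C)(C)C)c3)[C@@H]2O)c2OC(c3ccccc3)(c3ccccc3)Oc12)[C@@H](O)[C@H]1O[C@H]1c1ccc(OC(=O)C(C)(C)C)cc1 | intermediate (not isolated)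
24 | 6-{(2R,3R)-2-[3,4-bis(pivaloyloxy)phenyl]-3-hydroxy-7,8-(diphenylmethylenedioxy)flavan-4β-yl}-(2R,3R,4R)-2-(4-pivaloyloxyphenyl)-7,8-(diphenylmethylenedioxy)flavan-3,4-diol | CC(C)(C)C(=O)Oc1ccc([C@H]2Oc3c(cc([C@H]4c5ccc6OC(c7ccccc7)(c7ccccc7)Oc6c5O[C@H](c5ccc(OC(=O)C(C)(C)C)c(OC(=O)C(C)(C)C)c5)[C@@H]4O)c4OC(c5ccccc5)(c5ccccc5)Oc34)[C@@H](O)[C@H]2O)cc1 | intermediate
25 | 6-[(2R,3R)-2-(3,4-dihydroxyphenyl)-3-hydroxy-7,8-(diphenylmethylenedioxy)flavan-4β-yl]-(2R,3R,4R)-2-(4-hydroxyphenyl)-7,8-(diphenylmethylenedioxy)flavan-3,4-diol | Oc1ccc([C@H]2Oc3c(cc([C@H]4c5ccc6OC(c7ccccc7)(c7ccccc7)Oc6c5O[C@H](c5ccc(O)c(O)c5)[C@@H]4O)c4OC(c5ccccc5)(c5ccccc5)Oc34)[C@@H](O)[C@H]2O)cc1 | intermediate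
26 | epimesquitol-(4β→6)-epioritin-4α-ol | Oc1ccc([C@H]2Oc3c(cc([C@H]4c5ccc(O)c(O)c5O[C@H](c5ccc(O)c(O)c5)[C@@H]4O)c(O)c3O)[C@@H](O)[C@H]2O)cc1 | target

**Step count and risks**

Total steps: 18. Longest linear sequence: 11 steps (4 → 5 → 7 → 8 → 9 → 10 → 13 → 14 → 15 → 24 → 25 → 26; steps 3–10 and 16–18).

Steps most likely to fail:

1. Step 16 (proposed new method). The ortho C–C bond formation on the crowded, highly substituted phenolate may be slow, so that the epoxide is opened first by isopropoxide or in the 5-exo mode, and the facial selectivity at C-4 may be poor. The fallback sets out from 15 (with epoxy alcohol 20) and returns at 24, using known reaction types in separate steps. Phenol 15 opens 20 at the benzylic carbon under Ti(OiPr)4 mediation (distal-carbon-selective opening of a 2,3-epoxy alcohol by an O-nucleophile, inversion) to give the aryl ether diol F1. TEMPO/PhI(OAc)2 then oxidises only the primary alcohol to the α-hydroxy aldehyde F2. MgBr2·OEt2 in CH2Cl2 at low temperature finally effects a chelation-controlled intramolecular Friedel–Crafts hydroxyalkylation at C-4a (para to O-7), which closes the same ring at C-4–C-4a; the chelate forces O-4 syn to O-3 and so should give 24.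

2. Step 8 (proposed new method). The same cascade on the simple phenol may suffer from epimerisation of the cis-epoxy aldehyde before C–C bond formation or from 5-exo ring closure. The fallback sets out from 2 (with epoxy alcohol 9) and returns at 13. Ti(OiPr)4-mediated opening of 9 by phenol 2 at the benzylic carbon gives the aryl ether diol F3; selective TEMPO/PhI(OAc)2 oxidation gives the α-hydroxy aldehyde F4; Lewis-acid (MgBr2·OEt2) intramolecular Friedel–Crafts hydroxyalkylation then gives 13 (either C-4 epimer serves step 9).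

3. Step 9. The diol electrophile may self-condense through its own nucleophilic C-6 faster than it is captured, and part of the attack on 3 may go ortho to the silyl ether. The fallback sets out from 13 and returns at 14. Diol 13 is first trapped by phenylmethanethiol (BF3·OEt2 cat., CH2Cl2, −20 °C), a far better nucleophile than any arene present, as the 4β-benzylsulfanyl flavan-3-ol F5. This stable thioether is then activated with the thiophilic salt AgBF4 at low temperature under essentially neutral conditions in the presence of excess 3, which generates the cation slowly and only in the presence of the nucleophile, to give 14.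

**Further compounds**

F1 | step 16 | (2R,3R)-3-({7-[(2R,3R)-2-[3,4-bis(pivaloyloxy)phenyl]-3-hydroxy-7,8-(diphenylmethylenedioxy)flavan-4β-yl]-2,2-diphenyl-1,3-benzodioxol-4-yl}oxy)-3-(4-pivaloyloxyphenyl)propane-1,2-diol | CC(C)(C)C(=O)Oc1ccc([C@@H](Oc2ccc([C@H]3c4ccc5OC(c6ccccc6)(c6ccccc6)Oc5c4O[C@H](c4ccc(OC(=O)C(C)(C)C)c(OC(=O)C(C)(C)C)c4)[C@@H]3O)c3OC(c4ccccc4)(c4ccccc4)Oc23)[C@H](O)CO)cc1
F2 | step 16 | (2S,3R)-3-({7-[(2R,3R)-2-[3,4-bis(pivaloyloxy)phenyl]-3-hydroxy-7,8-(diphenylmethylenedioxy)flavan-4β-yl]-2,2-diphenyl-1,3-benzodioxol-4-yl}oxy)-2-hydroxy-3-(4-pivaloyloxyphenyl)propanal | CC(C)(C)C(=O)Oc1ccc([C@@H](Oc2ccc([C@H]3c4ccc5OC(c6ccccc6)(c6ccccc6)Oc5c4O[C@H](c4ccc(OC(=O)C(C)(C)C)c(OC(=O)C(C)(C)C)c4)[C@@H]3O)c3OC(c4ccccc4)(c4ccccc4)Oc23)[C@H](O)C=O)cc1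
F3 | step 8 | (2R,3R)-3-[3,4-bis(pivaloyloxy)phenyl]-3-[(2,2-diphenyl-1,3-benzodioxol-4-yl)oxy]propane-1,2-diol | CC(C)(C)C(=O)Oc1ccc([C@@H](Oc2cccc3OC(c4ccccc4)(c4ccccc4)Oc23)[C@H](O)CO)cc1OC(=O)C(C)(C)C
F4 | step 8 | (2S,3R)-3-[3,4-bis(pivaloyloxy)phenyl]-3-[(2,2-diphenyl-1,3-benzodioxol-4-yl)oxy]-2-hydroxypropanal | CC(C)(C)C(=O)Oc1ccc([C@@H](Oc2cccc3OC(c4ccccc4)(c4ccccc4)Oc23)[C@H](O)C=O)cc1OC(=O)C(C)(C)C
F5 | step 9 | (2R,3S)-4β-benzylsulfanyl-2-[3,4-bis(pivaloyloxy)phenyl]-7,8-(diphenylmethylenedioxy)flavan-3-ol | CC(C)(C)C(=O)Oc1ccc([C@H]2Oc3c(ccc4OC(c5ccccc5)(c5ccccc5)Oc34)[C@H](SCc3ccccc3)[C@H]2O)cc1OC(=O)C(C)(C)C
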